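The six-membered carbocycle of colupulone (ring carbons C1 prenyl-bearing, C2, C3 gem-diprenyl, C4, C5 isobutyryl-bearing, C6) is a 1,3,5-tricarbonyl array. It is cut at C1–C2 and C4–C5 into a malonyl unit (C2–C3–C4) and a 1,3-dinucleophile (C1–C6–C5). The key step is a [3+3] double C-acylation of a β-diketone dianion with 2,2-diprenylmalonyl dichloride. Intermolecular acylation gives a fully prenylated tetraketide acyl chloride, which closes the ring by the Claisen cyclisation used in polyketide biosynthesis. The precursors are an open-chain diketone and a diacid chloride of similar size; all five ring substituents are in place before ring closure.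

Key step: step 5

Remark: colupulone is achiral (the quaternary ring carbon carries two identical prenyl groups), so no stereocentre has to be set; the dienol drawn in the target SMILES is taken as the tautomer obtained on mild acidification.

Step 1
Reactants: 1 dimethyl malonate; 2 prenyl bromide (1-bromo-3-methylbut-2-ene, 2.2 equiv)
Product: 3 dimethyl 2,2-bis(3-methylbut-2-en-1-yl)malonate
Conditions: NaH (2.2 equiv), THF/DMF, 0 °C → rt
Reagents that add atoms: none
Why: Malonic ester alkylation carried out twice; the malonate enolate displaces the primary allylic bromide by SN2 at C1, and the reactive allylic halide allows the second alkylation to the quaternary carbon.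

Step 2
Reactants: 3 dimethyl 2,2-bis(3-methylbut-2-en-1-yl)malonate
Product: 4 2,2-bis(3-methylbut-2-en-1-yl)malonic acid
Conditions: KOH (6 equiv), MeOH/H2O, reflux; then cold 1 M HCl to pH 2, extraction, concentration without heating
Reagents that add atoms: potassium hydroxide, [K+].[OH-]
Why: Saponification (BAc2) of both hindered esters should go to completion at reflux because the dicarboxylate is stable; cold acidification should avoid decarboxylation and acid-catalysed lactonisation onto the prenyl groups.

Step 3
Reactants: 4 2,2-bis(3-methylbut-2-en-1-yl)malonic acid
Product: 5 2,2-bis(3-methylbut-2-en-1-yl)malonyl dichloride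
Conditions: 1-chloro-N,N,2-trimethylprop-1-en-1-amine (2.3 equiv), CH2Cl2, 0 °C → rt; volatiles removed, used directly
Reagents that add atoms: 1-chloro-N,N,2-trimethylprop-1-en-1-amine (Ghosez reagent), CC(C)=C(Cl)N(C)C
Why: Acid chloride formation with an α-chloroenamine is neutral and releases an inert amide instead of HCl, so the trisubstituted alkenes should not be hydrochlorinated; the diacid chloride has no α-hydrogen and cannot form a ketene.

Step 4
Reactants: 6 6-methylhept-5-en-2-one; 7 methyl isobutyrate (3 equiv)
Product: 8 2,9-dimethyldec-8-ene-3,5-dione
Conditions: NaH (2.5 equiv), THF, reflux, slow addition of 6; then cold dilute HCl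
Reagents that add atoms: none
Why: Crossed Claisen condensation of a methyl ketone with an ester; acylation at the methyl group is expected because it leads to the β-diketone enolate as thermodynamic sink, and excess ester with slow ketone addition should suppress self-aldol reaction.

Step 5
Reactants: 8 2,9-dimethyldec-8-ene-3,5-dione (2.0 equiv); 5 2,2-bis(3-methylbut-2-en-1-yl)malonyl dichloride (1.0 equiv)
Product: 11 colupulone, via diketone dianion 9 (not isolated), via acyclic tetraketide acyl chloride 10 (not isolated)
Conditions: 8, NaH (2.1 equiv), THF, 0 °C; n-BuLi (2.0 equiv), −78 → 0 °C; 5 added slowly under dilution, −78 °C → rt; DMAP (0.2 equiv), rt; degassed cold aq. citric acid, under Ar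
Reagents that add atoms: none
Why: NaH removes the central proton of 8 and n-BuLi then the less hindered CH2 proton (methylene before the isopropyl methine); the terminal carbanion of dianion 9 attacks one COCl of 5 to give the enolate of 10, whose doubly activated carbon attacks the second COCl in a ring-closing Claisen (Dieckmann-type) C-acylation, and enolisation then gives dienol 11. The closest known reaction types are the γ-acylation of β-diketone dianions and the Effenberger [3+3] cyclisation of malonyl dichlorides with ketone-derived 1,3-dinucleophiles to cyclohexane-1,3,5-triones. The six-membered carbocycle closes in a 6-(enolexo)-exo-trig mode, helped by the gem-diprenyl (Thorpe–Ingold) group. No stereocentre results, because the quaternary carbon carries two identical prenyl groups and the CH centres of 10 and of the first-formed triketone are enolised. The step needs C- over O-acylation in the ring closure and 1:1 over 2:1 coupling: the carbocycle should be the thermodynamic sink because it is trapped as its β-triketone enolate by the second equivalent of 9, DMAP should re-open any enol lactone as an acylpyridinium and return it to C-acylation, and slow addition of 5 under dilution should let intramolecular closure outrun a second intermolecular acylation. 5 has no α-hydrogen and cannot form a ketene, the prenyl groups are inert to the basic medium, and the air-sensitive product is worked up under argon with a weak acid to avoid chroman formation.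

Compound list
1 | dimethyl malonate | COC(=O)CC(=O)OC | starting material
2 | prenyl bromide (1-bromo-3-methylbut-2-ene) | CC(C)=CCBr | starting material
3 | dimethyl 2,2-bis(3-methylbut-2-en-1-yl)malonate | COC(=O)C(CC=C(C)C)(CC=C(C)C)C(=O)OC | intermediate
4 | 2,2-bis(3-methylbut-2-en-1-yl)malonic acid | OC(=O)C(CC=C(C)C)(CC=C(C)C)C(O)=O | intermediate
5 | 2,2-bis(3-methylbut-2-en-1-yl)malonyl dichloride | ClC(=O)C(CC=C(C)C)(CC=C(C)C)C(Cl)=O | intermediate
6 | 6-methylhept-5-en-2-one | CC(=O)CCC=C(C)C | starting material
7 | methyl isobutyrate (methyl 2-methylpropanoate) | COC(=O)C(C)C | starting material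
8 | 2,9-dimethyldec-8-ene-3,5-dione | CC(C)C(=O)CC(=O)CCC=C(C)C | intermediate
9 | sodium lithium dianion of 8 (deprotonated at C4 and C6) | CC(C)C(=O)[CH-]C(=O)[CH-]CCC=C(C)C.[Na+].[Li+] | intermediate
10 | 8-methyl-2,2,4-tris(3-methylbut-2-en-1-yl)-3,5,7-trioxononanoyl chloride (present as its enolate; C4 racemic and enolisable) | CC(C)C(=O)CC(=O)C(CC=C(C)C)C(=O)C(CC=C(C)C)(CC=C(C)C)C(Cl)=O | intermediate
11 | colupulone, 3,5-dihydroxy-2-(2-methylpropanoyl)-4,6,6-tris(3-methylbut-2-en-1-yl)cyclohexa-2,4-dien-1-one | CC(C)=CCC1=C(O)C(CC=C(C)C)(CC=C(C)C)C(=O)C(C(=O)C(C)C)=C1O | target

Total step count: 5. Longest linear sequence: 4 steps (steps 1, 2, 3, 5); the diketone branch is 2 steps (steps 4, 5).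

Steps most likely to fail

Step 5. The ring closure may go through oxygen to an enol lactone, a second dianion may acylate the remaining acyl chloride (2:1 coupling or oligomers), or the acidic product may quench the dianion. The fallback separates the two acylations and puts the ring closure under thermodynamic control. It sets out from 3 and comes back at 11. Mono-saponification of 3 (KOH, 1.0 equiv, MeOH, rt) should give 3-methoxy-2,2-bis(3-methylbut-2-en-1-yl)-3-oxopropanoic acid F1. The α-chloroenamine of step 3 should convert it into methyl 3-chloro-2,2-bis(3-methylbut-2-en-1-yl)-3-oxopropanoate F2. F2 should acylate dianion 9 (2 equiv, THF, −78 °C) at the terminal carbon only, giving methyl 8-methyl-2,2,4-tris(3-methylbut-2-en-1-yl)-3,5,7-trioxononanoate F3, which is isolated. A Dieckmann-type Claisen cyclisation of F3 under equilibrating conditions (NaOMe, MeOH, 50 °C) should then close the ring to 11, since methoxide re-opens any lactone and the β-triketone enolate is the sink.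

Step 3. The mono-activated malonic acid may lose CO2, or traces of HCl may add to the prenyl double bonds during formation and concentration of the moisture-sensitive diacid chloride. The fallback replaces the acyl chloride by a stable thioester acyl donor. It sets out from 4 and comes back at 11. Steglich thioesterification of 4 (PhSH, DCC, cat. DMAP, CH2Cl2, 0 °C → rt) should give S,S'-diphenyl 2,2-bis(3-methylbut-2-en-1-yl)propanebis(thioate) F4, which can be purified by chromatography. F4 then takes the place of 5 in the step-5 protocol with dianion 9; thiophenolate is the leaving group in both Claisen acylations, as with the thioesters of polyketide biosynthesis.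

Step 4. Self-aldol condensation of the ketone may compete, and part of the acylation may occur at the methylene instead of the methyl group. The fallback fixes the regiochemistry by kinetic enolate formation and reaches the diketone by oxidation. It sets out from 6 and comes back at 8. LDA (THF, −78 °C) should give the methyl-side enolate of 6, and aldol addition to isobutyraldehyde should give racemic 3-hydroxy-2,9-dimethyldec-8-en-5-one F5. Oxidation with Dess–Martin periodinane (CH2Cl2, rt) should then give 8.

Further compounds
F1 | step 5 | 3-methoxy-2,2-bis(3-methylbut-2-en-1-yl)-3-oxopropanoic acid | COC(=O)C(CC=C(C)C)(CC=C(C)C)C(O)=O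
F2 | step 5 | methyl 3-chloro-2,2-bis(3-methylbut-2-en-1-yl)-3-oxopropanoate | COC(=O)C(CC=C(C)C)(CC=C(C)C)C(Cl)=O
F3 | step 5 | methyl 8-methyl-2,2,4-tris(3-methylbut-2-en-1-yl)-3,5,7-trioxononanoate (racemic, C4 enolisable) | COC(=O)C(CC=C(C)C)(CC=C(C)C)C(=O)C(CC=C(C)C)C(=O)CC(=O)C(C)C
F4 | step 3 | S,S'-diphenyl 2,2-bis(3-methylbut-2-en-1-yl)propanebis(thioate) | O=C(Sc1ccccc1)C(CC=C(C)C)(CC=C(C)C)C(=O)Sc1ccccc1
F5 | step 4 | 3-hydroxy-2,9-dimethyldec-8-en-5-one (racemic) | CC(C)C(O)CC(=O)CCC=C(C)C
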